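**Retrosynthetic overview**

1. Target 19 ⇐ removal of the silyl and pivaloyl groups ⇐ C8–prenyl bond by Suzuki–Miyaura coupling on the C8 bromide of flavan-3-ol 16 ⇐ hydroboration–oxidation of 2H-chromene 14 anti to the C2 aryl group (sets C3).
2. 14 ⇐ C4–C4a bond by gold-catalysed 6-endo-dig hydroarylation of aryl propargyl ether 13. The strategy rests on C4 being an unsubstituted CH2 between C4a of ring A and C3: C4 can therefore come from a terminal alkyne carbon while the O1–C2 stereocentre is already in place.
3. 13 ⇐ O1–C2 bond by Mitsunobu inversion between bromophenol 6 and (R)-propargylic alcohol 12.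
4. 6 ⇐ 5-methoxyresorcinol 1 (bromine placed between the two oxygens by directed lithiation; it blocks C8 and later carries the prenyl group). 12 ⇐ 4-hydroxybenzaldehyde 7 and ethynylmagnesium bromide 9, with lipase resolution.
5. Ring order: rings A and B are bought; ring C (the pyran) is the only ring formed, in step 9.

Key step: step 9

Remark (assumption): lipase B is taken to follow Kazlauskas' rule on this substrate (aryl = large, ethynyl = medium group), so the (R)-acetate is the enantiomer cleaved in step 7; the configuration of 12 would be checked before step 8.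

**Route**

Step 1
Reactants: 1 5-methoxyresorcinol (5-methoxybenzene-1,3-diol)
Product: 2 1-methoxy-3,5-bis(methoxymethoxy)benzene
Conditions: MOMCl (2.5 equiv), i-Pr2NEt (3 equiv), CH2Cl2, 0 °C → rt
Reagents that add atoms: chloromethyl methyl ether, COCCl
Why: Base-mediated O-alkylation of both phenols (acetal-type etherification) should give the bis-MOM ether, whose two chelating OMOM groups are needed to direct the lithiation of step 2.

Step 2
Reactants: 2 1-methoxy-3,5-bis(methoxymethoxy)benzene
Product: 4 2-bromo-5-methoxy-1,3-bis(methoxymethoxy)benzene, via aryllithium 3 (not isolated)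
Conditions: n-BuLi (1.1 equiv), THF, 0 °C; then BrCl2C–CCl2Br, −78 °C → rt
Reagents that add atoms: n-butyllithium, [Li]CCCC (lithium of 3); 1,2-dibromo-1,1,2,2-tetrachloroethane, BrC(Cl)(Cl)C(Cl)(Cl)Br (bromine of 4)
Why: Directed ortho-metalation should take place at the carbon flanked by the two OMOM groups (cooperative chelation, stronger than that of OMe), and electrophilic bromination of the aryllithium then puts the bromine between the two oxygens.

Step 3
Reactants: 4 2-bromo-5-methoxy-1,3-bis(methoxymethoxy)benzene
Product: 5 2-bromo-5-methoxybenzene-1,3-diol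
Conditions: HCl (conc., cat.), MeOH, 40 °C
Reagents that add atoms: none
Why: Acid-catalysed transacetalisation to methanol removes both MOM groups as dimethoxymethane, while the aryl bromide and the methyl ether are inert.

Step 4
Reactants: 5 2-bromo-5-methoxybenzene-1,3-diol
Product: 6 2-bromo-3-(tert-butyldimethylsilyloxy)-5-methoxyphenol
Conditions: TBSCl (1.0 equiv, slow addition), imidazole, CH2Cl2, 0 °C
Reagents that add atoms: tert-butyldimethylsilyl chloride, CC(C)(C)[Si](C)(C)Cl
Why: Phenol silylation on a symmetric diol gives the same monosilyl ether whichever hydroxyl reacts; the step is close to statistical, so unreacted diol and bis-silyl ether would be recycled.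

Step 5
Reactants: 7 4-hydroxybenzaldehyde
Product: 8 4-formylphenyl pivalate
Conditions: PivCl, Et3N, DMAP (cat.), CH2Cl2, 0 °C → rt
Reagents that add atoms: pivaloyl chloride, CC(C)(C)C(Cl)=O
Why: DMAP-catalysed esterification of the phenol installs the hindered, electron-withdrawing pivalate that is meant to survive to the last step and to lower the tendency of the later C2–O1 bond to ionise.

Step 6
Reactants: 8 4-formylphenyl pivalate; 9 ethynylmagnesium bromide
Product: 11 (±)-4-(1-acetoxyprop-2-yn-1-yl)phenyl pivalate, via bromomagnesium alkoxide 10 (not isolated)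
Conditions: HC≡CMgBr (1.1 equiv), THF, −78 → 0 °C; then Ac2O, 0 °C → rt
Reagents that add atoms: acetic anhydride, CC(=O)OC(C)=O
Why: Grignard 1,2-addition to the aldehyde, which is far more electrophilic than the hindered aryl pivalate at low temperature, followed by acylation of the magnesium alkoxide in the same flask, should give the racemic propargylic acetate.

Step 7
Reactants: 11 (±)-4-(1-acetoxyprop-2-yn-1-yl)phenyl pivalate
Product: 12 4-[(1R)-1-hydroxyprop-2-yn-1-yl]phenyl pivalate
Conditions: immobilised Candida antarctica lipase B (Novozym 435), n-BuOH (3 equiv), MTBE, 30 °C, stopped at about 40–45% conversion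
Reagents that add atoms: none
Why: Enzymatic kinetic resolution by transesterification (alcoholysis) should cleave only the (R)-acetate (Kazlauskas' rule, aryl large and ethynyl medium), so the stereocentre that becomes C2 is set here as the (R)-alcohol while the (S)-acetate stays behind and the pivalate, a poor lipase substrate, is untouched.

Step 8
Reactants: 6 2-bromo-3-(tert-butyldimethylsilyloxy)-5-methoxyphenol; 12 4-[(1R)-1-hydroxyprop-2-yn-1-yl]phenyl pivalate
Product: 13 4-[(1S)-1-[2-bromo-3-(tert-butyldimethylsilyloxy)-5-methoxyphenoxy]prop-2-yn-1-yl]phenyl pivalate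
Conditions: PPh3, DIAD, toluene, −20 → 0 °C
Reagents that add atoms: none
Why: Mitsunobu etherification, in which the acidic ortho-bromophenol displaces the alkoxyphosphonium group in an SN2 step, should form the O1–C2 bond with inversion, (R)-12 giving (S)-13, the electron-poor pivaloyloxyphenyl group and the low temperature holding back ionisation.

Step 9
Reactants: 13 4-[(1S)-1-[2-bromo-3-(tert-butyldimethylsilyloxy)-5-methoxyphenoxy]prop-2-yn-1-yl]phenyl pivalate
Product: 14 4-[(2S)-8-bromo-7-(tert-butyldimethylsilyloxy)-5-methoxy-2H-chromen-2-yl]phenyl pivalate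
Conditions: Ph3PAuNTf2 (3 mol %), CH2Cl2, 4 Å MS, 0 °C → rt
Reagents that add atoms: none
Why: The cationic gold centre binds the terminal alkyne and makes its unsubstituted carbon electrophilic; the free ring A carbon next to the ether oxygen (the future C4a, also flanked by the methoxyl and para to the silyl ether) attacks it in a Friedel–Crafts sense, and rearomatisation with protodeauration of the vinylgold species releases the 2H-chromene. The closest known reaction type is the gold- or platinum-catalysed intramolecular hydroarylation of aryl propargyl ethers to 2H-chromenes. Ring C closes in the 6-endo-dig mode, which forms the C4–C4a bond. No stereocentre is created: C2 is not a reacting centre and carries the configuration fixed in steps 7 and 8 into the chromene. The step needs site selectivity on ring A, secured by the C8 bromine that occupies the only other position ortho to the ether oxygen, and endo rather than 5-exo closure, favoured by the electron-rich arene and the unsubstituted alkyne terminus. It also needs retention at C2, which the electron-withdrawing 4'-pivalate protects by making ionisation of the benzylic–propargylic C–O bond unfavourable.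

Step 10
Reactants: 14 4-[(2S)-8-bromo-7-(tert-butyldimethylsilyloxy)-5-methoxy-2H-chromen-2-yl]phenyl pivalate
Product: 16 4-[(2R,3S)-8-bromo-7-(tert-butyldimethylsilyloxy)-3-hydroxy-5-methoxychroman-2-yl]phenyl pivalate, via C3 alkylborane 15 (not isolated)
Conditions: BH3·SMe2 (1.5 equiv), THF, 0 °C → rt; then NaBO3·4H2O, THF/H2O, rt
Reagents that add atoms: borane–dimethyl sulfide, C[S+](C)[BH3-] (boron of 15); sodium perborate, [Na+].[Na+].O[B-]1(O)OO[B-](O)(O)OO1 (oxygen of 16)
Why: Hydroboration–oxidation, known for flav-3-enes, should add H–B syn on the face opposite the C2 aryl group with boron at C3 (away from the benzylic C4 of the electron-rich ring A and β to the withdrawing O1), and perborate oxidation with retention then gives the 3-hydroxyl trans to the aryl group, the C2 descriptor changing from S to R only because C3 now outranks the aryl group.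

Step 11
Reactants: 16 4-[(2R,3S)-8-bromo-7-(tert-butyldimethylsilyloxy)-3-hydroxy-5-methoxychroman-2-yl]phenyl pivalate; 17 prenylboronic acid pinacol ester
Product: 18 4-[(2R,3S)-7-(tert-butyldimethylsilyloxy)-3-hydroxy-5-methoxy-8-(3-methylbut-2-en-1-yl)chroman-2-yl]phenyl pivalate
Conditions: Pd(OAc)2 (5 mol %), t-BuXPhos (10 mol %), K3PO4 (aq), THF, 50 °C
Reagents that add atoms: none
Why: In this Suzuki–Miyaura coupling of an allylboronate, the bulky di-tert-butylbiarylphosphine should let the allylpalladium intermediate settle at its primary terminus before reductive elimination, giving the linear 3-methylbut-2-enyl group at C8, while the phosphate base is mild enough to spare the pivalate and the silyl ether.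

Step 12
Reactants: 18 4-[(2R,3S)-7-(tert-butyldimethylsilyloxy)-3-hydroxy-5-methoxy-8-(3-methylbut-2-en-1-yl)chroman-2-yl]phenyl pivalate
Product: 19 8-prenylafzelechin 5-methyl ether, (2R,3S)-2-(4-hydroxyphenyl)-5-methoxy-8-(3-methylbut-2-en-1-yl)chroman-3,7-diol
Conditions: K2CO3, MeOH (degassed), rt, under Ar; pH 7 buffer work-up
Reagents that add atoms: none
Why: Carbonate-mediated methanolysis should cleave the aryl pivalate (transesterification) and the aryl silyl ether in one operation, with ambient temperature and exclusion of air guarding against C2 epimerisation and phenol oxidation, and without acid that could cyclise the prenyl group onto the C7 hydroxyl.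

**Compound list**

1 | 5-methoxyresorcinol | COc1cc(O)cc(O)c1 | starting material
2 | 1-methoxy-3,5-bis(methoxymethoxy)benzene | COCOc1cc(OC)cc(OCOC)c1 | intermediate
3 | [4-methoxy-2,6-bis(methoxymethoxy)phenyl]lithium | COCOc1cc(OC)cc(OCOC)c1[Li] | intermediate
4 | 2-bromo-5-methoxy-1,3-bis(methoxymethoxy)benzene | COCOc1cc(OC)cc(OCOC)c1Br | intermediate
5 | 2-bromo-5-methoxybenzene-1,3-diol | COc1cc(O)c(Br)c(O)c1 | intermediate
6 | 2-bromo-3-(tert-butyldimethylsilyloxy)-5-methoxyphenol | COc1cc(O)c(Br)c(O[Si](C)(C)C(C)(C)C)c1 | intermediate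
7 | 4-hydroxybenzaldehyde | O=Cc1ccc(O)cc1 | starting material
8 | 4-formylphenyl pivalate | CC(C)(C)C(=O)Oc1ccc(C=O)cc1 | intermediate
9 | ethynylmagnesium bromide | C#C[Mg]Br | starting material
10 | bromomagnesium 1-(4-pivaloyloxyphenyl)prop-2-yn-1-olate (racemic) | C#CC(O[Mg]Br)c1ccc(OC(=O)C(C)(C)C)cc1 | intermediate
11 | (±)-4-(1-acetoxyprop-2-yn-1-yl)phenyl pivalate | C#CC(OC(C)=O)c1ccc(OC(=O)C(C)(C)C)cc1 | intermediate
12 | 4-[(1R)-1-hydroxyprop-2-yn-1-yl]phenyl pivalate | O[C@H](C#C)c1ccc(OC(=O)C(C)(C)C)cc1 | intermediate
13 | 4-[(1S)-1-[2-bromo-3-(tert-butyldimethylsilyloxy)-5-methoxyphenoxy]prop-2-yn-1-yl]phenyl pivalate | COc1cc(O[Si](C)(C)C(C)(C)C)c(Br)c(O[C@@H](C#C)c2ccc(OC(=O)C(C)(C)C)cc2)c1 | intermediate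
14 | 4-[(2S)-8-bromo-7-(tert-butyldimethylsilyloxy)-5-methoxy-2H-chromen-2-yl]phenyl pivalate | COc1cc(O[Si](C)(C)C(C)(C)C)c(Br)c2c1C=C[C@@H](c1ccc(OC(=O)C(C)(C)C)cc1)O2 | intermediate
15 | 4-[(2S,3S)-3-boranyl-8-bromo-7-(tert-butyldimethylsilyloxy)-5-methoxychroman-2-yl]phenyl pivalate (boron on C3, trans to the C2 aryl group; written as the monoalkylborane) | COc1cc(O[Si](C)(C)C(C)(C)C)c(Br)c2c1C[C@H]([BH2])[C@@H](c1ccc(OC(=O)C(C)(C)C)cc1)O2 | intermediate
16 | 4-[(2R,3S)-8-bromo-7-(tert-butyldimethylsilyloxy)-3-hydroxy-5-methoxychroman-2-yl]phenyl pivalate | COc1cc(O[Si](C)(C)C(C)(C)C)c(Br)c2c1C[C@H](O)[C@@H](c1ccc(OC(=O)C(C)(C)C)cc1)O2 | intermediate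
17 | prenylboronic acid pinacol ester | CC(C)=CCB1OC(C)(C)C(C)(C)O1 | starting material
18 | 4-[(2R,3S)-7-(tert-butyldimethylsilyloxy)-3-hydroxy-5-methoxy-8-(3-methylbut-2-en-1-yl)chroman-2-yl]phenyl pivalate | COc1cc(O[Si](C)(C)C(C)(C)C)c(CC=C(C)C)c2c1C[C@H](O)[C@@H](c1ccc(OC(=O)C(C)(C)C)cc1)O2 | intermediate
19 | 8-prenylafzelechin 5-methyl ether, (2R,3S)-2-(4-hydroxyphenyl)-5-methoxy-8-(3-methylbut-2-en-1-yl)chroman-3,7-diol | COc1cc(O)c(CC=C(C)C)c2c1C[C@H](O)[C@@H](c1ccc(O)cc1)O2 | target

**Step count**

Total: 12 steps. Longest linear sequence: 9 steps (steps 1–4, then 8–12); the aryl-alkyne fragment (steps 5–7) joins at step 8.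

**Steps most likely to fail**

Step 9 (gold hydroarylation). The gold-bound substrate may ionise at the benzylic–propargylic C–O bond, with loss of enantiomeric purity or ether cleavage, or may close through the internal alkyne carbon in the 5-exo mode. The fallback forms ring C by ring-closing metathesis at C3=C4 instead, without a Lewis acid. It sets out from phenol 6 (and alcohol 12) and comes back at chromene 14. Ortho-formylation of 6 (MgCl2, Et3N, paraformaldehyde, MeCN, reflux) should give 3-bromo-4-(tert-butyldimethylsilyloxy)-2-hydroxy-6-methoxybenzaldehyde F1. Wittig methylenation (Ph3PCH3Br, KOt-Bu, THF) should give 2-bromo-3-(tert-butyldimethylsilyloxy)-6-ethenyl-5-methoxyphenol F2. Mitsunobu coupling with 12 under the conditions of step 8 should give, with inversion, 4-[(1S)-1-[2-bromo-3-(tert-butyldimethylsilyloxy)-6-ethenyl-5-methoxyphenoxy]prop-2-yn-1-yl]phenyl pivalate F3. Semi-hydrogenation of the alkyne (H2, Pd/CaCO3 poisoned with Pb(OAc)2, quinoline) should give 4-[(1S)-1-[2-bromo-3-(tert-butyldimethylsilyloxy)-6-ethenyl-5-methoxyphenoxy]prop-2-en-1-yl]phenyl pivalate F4. Ring-closing metathesis (second-generation Grubbs catalyst, CH2Cl2, 40 °C) then closes the 2H-chromene 14 with loss of ethene.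

Step 11 (prenylation). Oxidative addition into the bromide flanked by two oxygen substituents may be slow, coupling may proceed through the tertiary allyl terminus to the reverse-prenyl isomer, or the base may cause protodebromination or desilylation. The fallback separates C–C bond formation from the choice of allyl terminus. It sets out from 16 and comes back at 18. Suzuki–Miyaura allylation with allylboronic acid pinacol ester (Pd(OAc)2, SPhos, K3PO4, toluene/H2O, 60 °C), which has no regiochemical ambiguity, should give 4-[(2R,3S)-8-allyl-7-(tert-butyldimethylsilyloxy)-3-hydroxy-5-methoxychroman-2-yl]phenyl pivalate F5. Olefin cross-metathesis with 2-methyl-2-butene (second-generation Grubbs catalyst, CH2Cl2, 40 °C) then converts the allyl into the prenyl group of 18.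

Step 8 (Mitsunobu). Displacement at the benzylic–propargylic carbon may acquire ionisation character and erode the enantiomeric purity, or the hindered ortho-bromophenol may couple slowly so that alkylation of the hydrazide competes. The fallback makes the O1–C2 bond by copper-catalysed enantioselective propargylic etherification through a copper allenylidene. It sets out from racemic acetate 11 and phenol 6 and comes back at 13 (CuOTf·0.5C6H6, chiral pybox ligand, i-Pr2NEt, non-nucleophilic solvent, −20 °C). The pybox enantiomer is chosen to deliver the (S)-ether. The process is enantioconvergent, so the resolution of step 7 is bypassed and no compound outside the list is made (F0).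

**Further compounds**

F1 | step 9 | 3-bromo-4-(tert-butyldimethylsilyloxy)-2-hydroxy-6-methoxybenzaldehyde | COc1cc(O[Si](C)(C)C(C)(C)C)c(Br)c(O)c1C=O
F2 | step 9 | 2-bromo-3-(tert-butyldimethylsilyloxy)-6-ethenyl-5-methoxyphenol | COc1cc(O[Si](C)(C)C(C)(C)C)c(Br)c(O)c1C=C
F3 | step 9 | 4-[(1S)-1-[2-bromo-3-(tert-butyldimethylsilyloxy)-6-ethenyl-5-methoxyphenoxy]prop-2-yn-1-yl]phenyl pivalate | COc1cc(O[Si](C)(C)C(C)(C)C)c(Br)c(O[C@@H](C#C)c2ccc(OC(=O)C(C)(C)C)cc2)c1C=C
F4 | step 9 | 4-[(1S)-1-[2-bromo-3-(tert-butyldimethylsilyloxy)-6-ethenyl-5-methoxyphenoxy]prop-2-en-1-yl]phenyl pivalate | COc1cc(O[Si](C)(C)C(C)(C)C)c(Br)c(O[C@@H](C=C)c2ccc(OC(=O)C(C)(C)C)cc2)c1C=C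
F5 | step 11 | 4-[(2R,3S)-8-allyl-7-(tert-butyldimethylsilyloxy)-3-hydroxy-5-methoxychroman-2-yl]phenyl pivalate | COc1cc(O[Si](C)(C)C(C)(C)C)c(CC=C)c2c1C[C@H](O)[C@@H](c1ccc(OC(=O)C(C)(C)C)cc1)O2
F0 | step 8 | none | none
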